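## Structural features

The target is (2R,3R)-3,5-dihydroxy-2-(4-hydroxy-3-methoxyphenyl)-7-methoxy-6-(3-methylbut-2-en-1-yl)chroman-4-one, a 2,3-trans dihydroflavonol. Ring C (O1–C2–C3–C4) is fused through C4a/C8a to a fully substituted phloroglucinol-type ring A and carries a guaiacyl ring B at C2. Ring A has a 5-OH hydrogen-bonded to the C4 carbonyl, a prenyl group at C6 and a methyl ether at C7, so the two oxygens that flank the prenyl group are different. The stereocentres C2 and C3 are adjacent. Their trans (diequatorial) arrangement is the thermodynamic one and C3, α to the ketone, can be equilibrated, so only C2 has to be set absolutely. Fragile elements are the prenyl alkene (electrophilic oxidants, acid-induced cyclisation onto the 5-OH), the α-ketol (aerial dehydrogenation to the flavonol, base-induced ring contraction) and the benzylic C2–O1 bond, which opens by retro-oxa-Michael or, once the 4'-OH is free, through a quinone methide. The real difficulty is twofold: C3 and C4 must be oxygenated although the prenyl alkene is the most electron-rich π-bond, and only the 5-oxygen may be unmasked. The key step uses the fact that the O1–C2–C3–C4 unit of ring C maps onto a salicylaldehyde (O1 and C4 already on ring A) and a cinnamaldehyde (C2, C3 and a formyl carbon on C3 that is excised later).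

## Logic of the disconnections

**16 ⇒ 15.** The aryl O–CH2 acetal bond at O4' is cut last. A free 4'-OH para to C2 would let the C2–O1 bond open to a quinone methide in every basic step, so ring B stays masked to the end. The forward step must cleave an aryl acetal with acid mild enough to spare the prenyl group next to the free 5-OH and the α-ketol.

**15 ⇒ 14.** The O–CH3 bond at O5 is cut. The two ethers that flank the prenyl group become distinguishable only once C4 is a carbonyl, because only O5 is chelated to it. Cutting here lets ring A travel as a symmetric dimethyl ether all the way back to 1. The forward step needs a chelation-driven demethylation that neither protonates nor halogenates the prenyl alkene, which excludes boron trihalides.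

**14 ⇒ 13.** A formyl group is put back on C3 (C3–CHO bond). It is the carbon that the annulation delivers and that activates C3=C4. With it, C3 is quaternary and its configuration, like that at C4, becomes irrelevant. The forward retro-Claisen cleavage must use a base too weak to open ring C or dehydrogenate the ketol, and the C3–OH bond is then set trans to the aryl group under thermodynamic control.

**13 ⇒ 12 ⇒ 11 ⇒ 10.** The C4 carbonyl is traced to the secondary alcohol, the C4–OH bond to an oxirane, and both C–O bonds (C3–O, C4–O) to the C3=C4 alkene. Oxygen has to come from a nucleophilic oxidant, since any electrophilic one would prefer the prenyl alkene, and the formyl group makes C3=C4 the only electron-poor alkene. The gain is that 10 has one stereocentre and no sp3 oxygen. The forward steps must avoid peroxide attack on the aldehyde, retro-aldol cleavage of 12 and base epimerisation of C2.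

**10 ⇒ 7 + 9.** The O1–C2 and C3–C4 bonds are cut, which opens ring C and removes the only stereocentre. Both fragments are aldehydes of similar size, so the route is convergent. The forward annulation must set C2 by catalyst control and has to work on a hindered, electron-rich, chelated aldehyde.

**9 ⇒ 8.** The O–CH2 bond of the MOM ether is cut, leading to a commercial phenol. The forward alkylation only has to be selective for the phenol oxygen.

**7 ⇒ 6.** The aryl–CHO bond ortho to the phenol is cut. The two ortho positions of 6 are equivalent and the para position is blocked, so regiochemistry cannot go wrong. The forward formylation must be non-acidic because of the prenyl group.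

**6 ⇒ 5 ⇒ 4.** The aryl C–O bond is traced to a C–B and then to a C–H bond. The position is meta to both methoxy groups and unreachable by electrophilic substitution, but it is the only C–H of 4 without an ortho substituent. The forward borylation must leave the trisubstituted alkene alone, and the boronate oxidation must be non-electrophilic.

**4 ⇒ 3 ⇒ 1 + 2.** The aryl–CH2 bond is cut. The carbon between the two methoxy groups of 1 is the site of directed lithiation, so the prenyl group is placed exactly between the two future ring-A oxygens. The forward coupling must occur at the primary carbon of 2 without allylic transposition.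

## Other disconnections considered

**Alternative 1:** The cut is at C8a–O1 and C4a–C4, so that ring A is attached last to a C4–C3–C2 chain that already carries both stereocentres as an acetonide. In the forward step the ortho-silylaryl triflate A1 (about three steps from 6) would be treated with CsF in the presence of the acetonide acid A2 (from asymmetric dihydroxylation of the MOM-protected ferulate ester). The carboxylate oxygen would add to the aryne carbon remote from the methoxy group, the aryl anion would attack the carbonyl and the four-membered intermediate would open to the hydroxyaryl ketone A3. Acetonide removal and Mitsunobu ring closure with inversion at the benzylic carbon would then lead to 14.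
- In its favour: both stereocentres come from a dihydroxylation of predictable sense; the C3 oxygen is present from the start; no traceless carbon and no redox adjustment at C3/C4 are needed; the methoxy group steers the aryne regiochemistry. On stereochemical certainty this plan is the better of the two.
- Against it here: an aryne is generated with fluoride at elevated temperature beside a prenyl group, which is a good ene partner for arynes. Acetonide hydrolysis has to spare the MOM group and the prenyl alkene. The Mitsunobu closure at a p-alkoxybenzylic carbinol may ionise.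
- Comparison: it needs the same 5-O-demethylation as the chosen plan, so it is equal on that point. It is longer by roughly four to five steps. Mechanistically it replaces one catalytic annulation by a stoichiometric aryne insertion plus a separate ring closure.

**Alternative 2:** The cut is through ring A (C5–C6, C7–C8, C4a–C5), which would be built last. In the forward step the diazo ketone A4 would undergo photochemical Wolff rearrangement to a vinylketene. This would add the ynol ether A5 by [2+2] cycloaddition with the nucleophilic alkyne carbon bonding to the ketene carbonyl carbon. 4π ring opening, 6π closure and tautomerisation would give the phenol A6 (Danheiser benzannulation).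
- In its favour: the polarity of the ynol ether fixes the whole ring-A pattern; the 5-OH emerges free and the 7-oxygen as its methyl ether, so no selective demethylation is needed. On this point it is the better plan. The prenyl group enters inside a small alkyne and never meets an oxidant, three C–C bonds form in one operation, and one acid step would remove both MOM groups of A6.
- Against it here: A4 is itself a chiral 2-aryl-3-alkoxy-dihydropyranone whose enantioselective preparation and diazo transfer are a multi-step problem. Its C2–O bond is β to an enone and can open under the basic and thermal conditions involved. Irradiation meets an aryl enone chromophore, A5 is volatile and hydrolytically labile, and a vinylketene whose alkene is part of a vinylogous ester is untested in this cascade.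
- Comparison: the bond economy of the key step is higher than in the chosen plan, but the overall sequence would be clearly longer and the stereocentres would have to survive the most forcing step.

**Alternative 3:** The cut is at C3=C4. In the forward step the second-generation Grubbs catalyst would join the vinyl group of the allylic aryl ether and the methylene of the silyl enol ether in A7 with loss of ethylene, closing ring C as the flavanone silyl enol ether A8. Rubottom-type oxidation anti to the aryl group and desilylation would give 14.
- In its favour: C4 arrives at the ketone oxidation level, no carbon has to be excised and only ethylene is lost. On redox and atom economy this plan is equal or better.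
- Against it here: the Rubottom oxidation needs a peracid or dioxirane, which the prenyl alkene also accepts; this is the chemoselectivity problem that the formyl strategy avoids. The enol ether is 1,1-disubstituted, electron-rich and flanked by two ortho substituents, and the ruthenium alkylidene may engage the prenyl group. A7 is a doubly activated (benzylic and allylic) aryl ether that can ionise or undergo aromatic Claisen rearrangement at metathesis temperatures, and its enantioselective formation from a hindered, chelated phenol is the hard step of that route.
- Comparison: the step count would be about equal to that of the chosen plan. C2 would be set before ring closure and not during it, and the risk moves from the oxygenation sequence to the etherification and the oxidant selectivity.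

Key step: step 5

Remark: the target is read as the (2R,3R)-trans isomer; the two annulation partners, the chromene aldehyde and the target have the same spatial arrangement at C2 and consistent substitution, so no structure needs correction. The future 5-oxygen is kept as a methyl ether because a salicylaldehyde with a differently protected 6-oxygen cannot be reached regioselectively in as few steps. The demethylation is therefore planned with MgI2·OEt2. Compounds 1, 2 and 8 are taken as commercial.

## Steps

Step 1
Reactants: 1 1,3-dimethoxybenzene; 2 prenyl bromide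
Product: 4 1,3-dimethoxy-2-(3-methylbut-2-en-1-yl)benzene, via 2,6-dimethoxyphenyllithium 3 (not isolated)
Conditions: n-BuLi, THF, 0 °C to rt; then CuBr·SMe2 (10 mol %), 2, −78 °C to rt
Reagents that add atoms: none
Why: Directed ortho-metalation removes the most acidic proton, between the two methoxy groups, and the aryl metal displaces the primary allylic bromide at its less hindered α-carbon (copper-assisted allylic substitution), which places the prenyl group between two equivalent ethers.

Step 2
Reactants: 4 1,3-dimethoxy-2-(3-methylbut-2-en-1-yl)benzene
Product: 6 3,5-dimethoxy-4-(3-methylbut-2-en-1-yl)phenol, via pinacol boronate 5 (not isolated)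
Conditions: [Ir(OMe)(cod)]2 (1.5 mol %), 4,4'-di-tert-butyl-2,2'-bipyridine (3 mol %), B2pin2 (0.6 equiv), THF, 60 °C; then NaOH, 30% H2O2, THF/H2O, 0 °C
Reagents that add atoms: hydrogen peroxide, OO (phenol oxygen of 6); bis(pinacolato)diboron, CC1(C)OB(OC1(C)C)B1OC(C)(C)C(C)(C)O1 (boryl group of 5 only)
Why: Iridium-catalysed aromatic C–H borylation (Hartwig–Miyaura type) is sterically controlled and takes the only C–H bond without an ortho substituent, C5, while a trisubstituted alkene is a poor substrate for the catalyst; oxidation of the boronate with basic hydrogen peroxide, which does not epoxidise an unactivated alkene, gives the phenol at the same carbon.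

Step 3
Reactants: 6 3,5-dimethoxy-4-(3-methylbut-2-en-1-yl)phenol
Product: 7 2-hydroxy-4,6-dimethoxy-5-(3-methylbut-2-en-1-yl)benzaldehyde
Conditions: MgCl2, Et3N, (CH2O)n, MeCN, reflux
Reagents that add atoms: formaldehyde (as paraformaldehyde), C=O
Why: Casnati–Skattebøl ortho-formylation: the magnesium phenoxide delivers formaldehyde only to the ortho position and the benzylic alkoxide is oxidised in situ by a second formaldehyde (Oppenauer-type hydride transfer); both ortho positions are equivalent, the para position is blocked, and the basic medium spares the alkene.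

Step 4
Reactants: 8 coniferaldehyde
Product: 9 (E)-3-[3-methoxy-4-(methoxymethoxy)phenyl]prop-2-enal
Conditions: MOMCl, iPr2NEt, CH2Cl2, 0 °C to rt
Reagents that add atoms: chloromethyl methyl ether, COCCl
Why: O-Alkylation of the phenol with an α-chloro ether (Williamson type); the MOM ether keeps the 4'-oxygen from competing as a nucleophile in step 5 and from labilising the C2–O1 bond later, and it withstands the base, peroxide and oxidant of steps 5 to 7.

Step 5
Reactants: 7 2-hydroxy-4,6-dimethoxy-5-(3-methylbut-2-en-1-yl)benzaldehyde; 9 (E)-3-[3-methoxy-4-(methoxymethoxy)phenyl]prop-2-enal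
Product: 10 (2R)-5,7-dimethoxy-2-[3-methoxy-4-(methoxymethoxy)phenyl]-6-(3-methylbut-2-en-1-yl)-2H-chromene-3-carbaldehyde
Conditions: (S)-2-[diphenyl(trimethylsilyloxy)methyl]pyrrolidine (20 mol %), 2-nitrobenzoic acid (20 mol %), 4 Å molecular sieves, toluene, 20 °C
Reagents that add atoms: none
Why: Condensation of 9 with the secondary amine, assisted by the acid co-catalyst, gives the (E)-s-trans iminium ion; the phenol oxygen of 7 adds to its β-carbon (O1–C2) and the enamine so formed attacks the neighbouring aryl aldehyde (C3–C4) in a 6-(enolexo)-exo-trig aldol closure of ring C. Loss of water and hydrolysis release the catalyst and leave the conjugated 2H-chromene-3-carbaldehyde, which can no longer revert by retro-oxa-Michael. The closest known reaction type is the diarylprolinol silyl ether-catalysed domino oxa-Michael/aldol condensation of salicylaldehydes with cinnamaldehydes. The single new stereocentre, C2, is set by the catalyst: the CPh2(OSiMe3) group of the (S)-amine screens the Re face of the β-carbon, oxygen enters from the Si face, and this is R at C2 because C3 outranks the aryl group. The step needs enantiofacial selectivity and fast trapping of the reversible oxa-Michael adduct; the weak acid, the sieves, ambient temperature, a limited reaction time and a non-polar solvent that suppresses the uncatalysed phenoxide pathway serve this. Chemoselectivity rests on the substrates: 7 has one free phenol and a non-enolisable aldehyde, 9 has its phenol masked, and the prenyl alkene is inert to aminocatalysis. The antipodal catalyst is equally available should the sense of induction have to be inverted.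

Step 6
Reactants: 10 (2R)-chromene-3-carbaldehyde
Product: 12 (2R)-3,4-dihydroxy-5,7-dimethoxy-2-[3-methoxy-4-(methoxymethoxy)phenyl]-6-(3-methylbut-2-en-1-yl)chromane-3-carbaldehyde, via oxirane 11 (not isolated)
Conditions: 30% H2O2, NaOH (0.5 equiv), THF/H2O, 0 °C; Na2S2O3; then aqueous NaH2PO4 (pH 4–5), rt
Reagents that add atoms: hydrogen peroxide, OO (oxirane oxygen, later the 3-OH); water, O (4-OH)
Why: Weitz–Scheffer nucleophilic epoxidation: hydroperoxide adds to C4 of the only electron-poor alkene and the enolate closes onto oxygen, while the prenyl alkene is inert to a nucleophilic oxidant (no nitrile or methanol co-solvent, which would create an electrophilic peroxyimidic acid or a 4-methyl ether). The benzylic C4–O bond of the oxirane, activated by three ring-A oxygens, then ionises in the mildly acidic aqueous phase and is captured by water. The configurations at C3 and C4 are immaterial because both centres are erased in step 7; C2 is not involved.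

Step 7
Reactants: 12 (2R)-3,4-dihydroxychromane-3-carbaldehyde
Product: 14 (2R,3R)-3-hydroxy-5,7-dimethoxy-2-[3-methoxy-4-(methoxymethoxy)phenyl]-6-(3-methylbut-2-en-1-yl)chroman-4-one, via formyl ketone 13 (not isolated)
Conditions: IBX, DMSO, rt; then MeOH, K2CO3, 0 °C, argon
Reagents that add atoms: none
Why: IBX oxidises the secondary benzylic alcohol of a 1,2-diol to the ketol without glycol cleavage and leaves the tertiary alcohol, the aldehyde and the alkene untouched. The non-enolisable α-formyl ketone then undergoes retro-Claisen deformylation (methoxide adds to the aldehyde, the C3–CHO bond breaks, methyl formate leaves). The enediolate is protonated at C3 and equilibrates under the same mild base to the diequatorial 2,3-trans isomer, so C3 (R) is set under thermodynamic control by the fixed C2 centre.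

Step 8
Reactants: 14 (2R,3R)-3-hydroxy-5,7-dimethoxyflavanone MOM ether
Product: 15 (2R,3R)-3,5-dihydroxy-7-methoxy-2-[3-methoxy-4-(methoxymethoxy)phenyl]-6-(3-methylbut-2-en-1-yl)chroman-4-one
Conditions: MgI2·OEt2 (4 equiv), THF, 55 °C; dilute aqueous HCl work-up
Reagents that add atoms: none
Why: Chelation-controlled ether cleavage: magnesium binds the C4 carbonyl and the peri 5-methoxy oxygen and iodide removes the methyl group by SN2, while the 7- and 3'-methoxy groups are not chelated. This reagent type is known to demethylate a 5-methoxy prenylflavanone without cyclising or hydrohalogenating the prenyl group, which boron trihalides do not guarantee; partial loss of the MOM group here would be harmless.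

Step 9
Reactants: 15 (2R,3R)-5-hydroxy MOM ether
Product: 16 (2R,3R)-3,5-dihydroxy-2-(4-hydroxy-3-methoxyphenyl)-7-methoxy-6-(3-methylbut-2-en-1-yl)chroman-4-one
Conditions: 3 M HCl, MeOH, 40 °C
Reagents that add atoms: none
Why: Acid-catalysed acetal exchange removes the aryl MOM ether as dimethoxymethane; dilute acid in methanol at moderate temperature leaves both ketol stereocentres intact and stays below the threshold for cyclisation of the prenyl group onto the hydrogen-bonded 5-OH.

## Compound list

1 | 1,3-dimethoxybenzene | COc1cccc(OC)c1 | starting material
2 | prenyl bromide (1-bromo-3-methylbut-2-ene) | CC(C)=CCBr | starting material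
3 | 2,6-dimethoxyphenyllithium | COc1cccc(OC)c1[Li] | intermediate
4 | 1,3-dimethoxy-2-(3-methylbut-2-en-1-yl)benzene | COc1cccc(OC)c1CC=C(C)C | intermediate
5 | 2-[3,5-dimethoxy-4-(3-methylbut-2-en-1-yl)phenyl]-4,4,5,5-tetramethyl-1,3,2-dioxaborolane | COc1cc(B2OC(C)(C)C(C)(C)O2)cc(OC)c1CC=C(C)C | intermediate
6 | 3,5-dimethoxy-4-(3-methylbut-2-en-1-yl)phenol | COc1cc(O)cc(OC)c1CC=C(C)C | intermediate
7 | 2-hydroxy-4,6-dimethoxy-5-(3-methylbut-2-en-1-yl)benzaldehyde | COc1cc(O)c(C=O)c(OC)c1CC=C(C)C | intermediate
8 | coniferaldehyde, (E)-3-(4-hydroxy-3-methoxyphenyl)prop-2-enal | COc1cc(/C=C/C=O)ccc1O | starting material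
9 | (E)-3-[3-methoxy-4-(methoxymethoxy)phenyl]prop-2-enal | COCOc1ccc(/C=C/C=O)cc1OC | intermediate
10 | (2R)-5,7-dimethoxy-2-[3-methoxy-4-(methoxymethoxy)phenyl]-6-(3-methylbut-2-en-1-yl)-2H-chromene-3-carbaldehyde | COc1cc([C@H]2Oc3cc(OC)c(CC=C(C)C)c(OC)c3C=C2C=O)ccc1OCOC | intermediate
11 | (2R)-3,4-epoxy-5,7-dimethoxy-2-[3-methoxy-4-(methoxymethoxy)phenyl]-6-(3-methylbut-2-en-1-yl)chromane-3-carbaldehyde (oxirane expected mainly anti to the aryl group; C3/C4 left open, both epimers converge in step 7) | COc1cc([C@H]2Oc3cc(OC)c(CC=C(C)C)c(OC)c3C4OC24C=O)ccc1OCOC | intermediate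
12 | (2R)-3,4-dihydroxy-5,7-dimethoxy-2-[3-methoxy-4-(methoxymethoxy)phenyl]-6-(3-methylbut-2-en-1-yl)chromane-3-carbaldehyde (C3/C4 epimers, both converge in step 7) | COc1cc([C@H]2Oc3cc(OC)c(CC=C(C)C)c(OC)c3C(O)C2(O)C=O)ccc1OCOC | intermediate
13 | (2R)-3-hydroxy-5,7-dimethoxy-2-[3-methoxy-4-(methoxymethoxy)phenyl]-6-(3-methylbut-2-en-1-yl)-4-oxochromane-3-carbaldehyde (C3 epimers) | COc1cc([C@H]2Oc3cc(OC)c(CC=C(C)C)c(OC)c3C(=O)C2(O)C=O)ccc1OCOC | intermediate
14 | (2R,3R)-3-hydroxy-5,7-dimethoxy-2-[3-methoxy-4-(methoxymethoxy)phenyl]-6-(3-methylbut-2-en-1-yl)chroman-4-one | COc1cc([C@H]2Oc3cc(OC)c(CC=C(C)C)c(OC)c3C(=O)[C@@H]2O)ccc1OCOC | intermediate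
15 | (2R,3R)-3,5-dihydroxy-7-methoxy-2-[3-methoxy-4-(methoxymethoxy)phenyl]-6-(3-methylbut-2-en-1-yl)chroman-4-one | COc1cc([C@H]2Oc3cc(OC)c(CC=C(C)C)c(O)c3C(=O)[C@@H]2O)ccc1OCOC | intermediate
16 | (2R,3R)-3,5-dihydroxy-2-(4-hydroxy-3-methoxyphenyl)-7-methoxy-6-(3-methylbut-2-en-1-yl)chroman-4-one | COc1cc([C@H]2Oc3cc(OC)c(CC=C(C)C)c(O)c3C(=O)[C@@H]2O)ccc1O | target

## Step count and least certain steps

Total: 9 steps. Longest linear sequence: 8 steps (steps 1, 2, 3, 5, 6, 7, 8, 9 from 1); step 4 is a one-step branch from 8.

**Step 5 (key step).** The aldol closure onto a hindered, chelated, electron-rich aldehyde may be slow. The reversible oxa-Michael addition and the uncatalysed background reaction could then erode the enantioselectivity, the electron-rich enal gives a less electrophilic iminium ion, and long exposure to the amine could racemise the product through dienamine formation at C2. Fallback, from 7 and 9 back to 10: base-mediated annulation without a chiral catalyst (K2CO3, dioxane, reflux, phenoxide oxa-Michael addition then aldol condensation) would give the racemic chromene aldehyde F1, whose enantiomers would be separated by preparative chromatography on a chiral stationary phase; the (2R)-enantiomer is 10.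

**Step 6.** The push–pull conjugation of ring A with the enal may slow the hydroperoxide addition. The harsher base then needed could cause expulsion of the phenoxide O1 from the intermediate enolate (ring opening and loss of C2 configuration), peroxide attack on the aldehyde (Dakin or Baeyer–Villiger type), retro-aldol cleavage of the C3–C4 bond in the diol, or a 1,2-formyl shift during the acid stage. Fallback, from 10 back to 13: copper-catalysed conjugate borylation (CuCl, NaOt-Bu, Xantphos, B2pin2, MeOH, THF) would give the β-boryl aldehyde F2. Oxidation with NaBO3·4H2O would give the β-hydroxy aldehyde F3, and IBX the enolised 3-formylflavanone F4. Hydroxylation of F4 at C3 with 2-(phenylsulfonyl)-3-phenyloxaziridine and a trace of base, an oxygen donor that does not epoxidise an isolated alkene, would give 13, which is deformylated as in step 7.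

**Step 7.** The oxidant may cleave the C3–C4 bond of the diol. In the base stage the enediolate may expel O1 (ring opening, loss of C2 configuration), the ketol may be dehydrogenated by traces of air to the flavonol, or the cis-to-trans equilibration at C3 may stay incomplete. Fallback, from 12 back to 14: Pinnick oxidation (NaClO2, NaH2PO4, excess 2-methyl-2-butene, t-BuOH/H2O) of the aldehyde would give the hydroxy acid F5. IBX oxidation at C4 would give the β-keto acid F6, which loses carbon dioxide without any base through the enediol and ketonises to 14.

**Step 8.** Chelation of magnesium between the 3-OH and the carbonyl may compete with the 5-methoxy chelate and slow the demethylation. Prolonged heating with a Lewis acid and iodide could then open ring C (epimerisation) or add to the prenyl alkene. Fallback, from 7 to 16, which moves the ether exchange to the robust achiral aldehyde: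
- Pivaloylation of 7 (PivCl, Et3N, DMAP) gives the pivalate F7.
- Chelation-controlled cleavage of the methoxy group ortho to the formyl group (MgI2·OEt2, toluene/Et2O) gives the phenol F8.
- MOMCl/iPr2NEt gives the MOM ether F9, and K2CO3/MeOH removes the pivalate to give the salicylaldehyde F10.
- F10 is carried through steps 5 to 7 as the chromene aldehyde F11, the oxirane F12 (not isolated), the diol F13, the formyl ketone F14 (not isolated) and the bis-MOM dihydroflavonol F15.
- The conditions of step 9 then remove both MOM groups of F15 and give 16 without any late demethylation.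

**Step 2.** The iridium catalyst with HBpin or B2pin2 may hydroborate the prenyl alkene or borylate its allylic or vinylic C–H bonds, and borylation of the electron-rich arene may be slow. Fallback, from 2 together with purchased 3,5-dimethoxyphenol F16, back to 6: silylation (TIPSCl, imidazole) gives the silyl ether F17. Lithiation with n-BuLi between the two methoxy groups (the bulky silyl ether blocks its own ortho positions) gives the aryllithium F18. Prenylation with 2 (CuBr·SMe2) gives the silyl ether F19, and TBAF releases 6; the oxygen is thus in place before the alkene is introduced.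

## Further compounds

F1 | step 5 | racemic 5,7-dimethoxy-2-[3-methoxy-4-(methoxymethoxy)phenyl]-6-(3-methylbut-2-en-1-yl)-2H-chromene-3-carbaldehyde | COc1cc(C2Oc3cc(OC)c(CC=C(C)C)c(OC)c3C=C2C=O)ccc1OCOC
F2 | step 6 | (2S)-5,7-dimethoxy-2-[3-methoxy-4-(methoxymethoxy)phenyl]-6-(3-methylbut-2-en-1-yl)-4-(4,4,5,5-tetramethyl-1,3,2-dioxaborolan-2-yl)chromane-3-carbaldehyde (same spatial arrangement at C2 as 10; C3/C4 epimers) | COc1cc([C@H]2Oc3cc(OC)c(CC=C(C)C)c(OC)c3C(B4OC(C)(C)C(C)(C)O4)C2C=O)ccc1OCOC
F3 | step 6 | (2S)-4-hydroxy-5,7-dimethoxy-2-[3-methoxy-4-(methoxymethoxy)phenyl]-6-(3-methylbut-2-en-1-yl)chromane-3-carbaldehyde (same spatial arrangement at C2 as 10; C3/C4 epimers) | COc1cc([C@H]2Oc3cc(OC)c(CC=C(C)C)c(OC)c3C(O)C2C=O)ccc1OCOC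
F4 | step 6 | (2S)-5,7-dimethoxy-2-[3-methoxy-4-(methoxymethoxy)phenyl]-6-(3-methylbut-2-en-1-yl)-4-oxochromane-3-carbaldehyde (same spatial arrangement at C2 as 10; enolised at C3) | COc1cc([C@H]2Oc3cc(OC)c(CC=C(C)C)c(OC)c3C(=O)C2C=O)ccc1OCOC
F5 | step 7 | (2R)-3,4-dihydroxy-5,7-dimethoxy-2-[3-methoxy-4-(methoxymethoxy)phenyl]-6-(3-methylbut-2-en-1-yl)chromane-3-carboxylic acid (C3/C4 epimers) | COc1cc([C@H]2Oc3cc(OC)c(CC=C(C)C)c(OC)c3C(O)C2(O)C(=O)O)ccc1OCOC
F6 | step 7 | (2R)-3-hydroxy-5,7-dimethoxy-2-[3-methoxy-4-(methoxymethoxy)phenyl]-6-(3-methylbut-2-en-1-yl)-4-oxochromane-3-carboxylic acid (C3 epimers) | COc1cc([C@H]2Oc3cc(OC)c(CC=C(C)C)c(OC)c3C(=O)C2(O)C(=O)O)ccc1OCOC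
F7 | step 8 | 2-formyl-3,5-dimethoxy-4-(3-methylbut-2-en-1-yl)phenyl pivalate | COc1cc(OC(=O)C(C)(C)C)c(C=O)c(OC)c1CC=C(C)C
F8 | step 8 | 2-formyl-3-hydroxy-5-methoxy-4-(3-methylbut-2-en-1-yl)phenyl pivalate | COc1cc(OC(=O)C(C)(C)C)c(C=O)c(O)c1CC=C(C)C
F9 | step 8 | 2-formyl-5-methoxy-3-(methoxymethoxy)-4-(3-methylbut-2-en-1-yl)phenyl pivalate | COc1cc(OC(=O)C(C)(C)C)c(C=O)c(OCOC)c1CC=C(C)C
F10 | step 8 | 2-hydroxy-4-methoxy-6-(methoxymethoxy)-5-(3-methylbut-2-en-1-yl)benzaldehyde | COc1cc(O)c(C=O)c(OCOC)c1CC=C(C)C
F11 | step 8 | (2R)-7-methoxy-5-(methoxymethoxy)-2-[3-methoxy-4-(methoxymethoxy)phenyl]-6-(3-methylbut-2-en-1-yl)-2H-chromene-3-carbaldehyde | COc1cc([C@H]2Oc3cc(OC)c(CC=C(C)C)c(OCOC)c3C=C2C=O)ccc1OCOC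
F12 | step 8 | (2R)-3,4-epoxy-7-methoxy-5-(methoxymethoxy)-2-[3-methoxy-4-(methoxymethoxy)phenyl]-6-(3-methylbut-2-en-1-yl)chromane-3-carbaldehyde (C3/C4 epimers) | COc1cc([C@H]2Oc3cc(OC)c(CC=C(C)C)c(OCOC)c3C4OC24C=O)ccc1OCOC
F13 | step 8 | (2R)-3,4-dihydroxy-7-methoxy-5-(methoxymethoxy)-2-[3-methoxy-4-(methoxymethoxy)phenyl]-6-(3-methylbut-2-en-1-yl)chromane-3-carbaldehyde (C3/C4 epimers) | COc1cc([C@H]2Oc3cc(OC)c(CC=C(C)C)c(OCOC)c3C(O)C2(O)C=O)ccc1OCOC
F14 | step 8 | (2R)-3-hydroxy-7-methoxy-5-(methoxymethoxy)-2-[3-methoxy-4-(methoxymethoxy)phenyl]-6-(3-methylbut-2-en-1-yl)-4-oxochromane-3-carbaldehyde (C3 epimers) | COc1cc([C@H]2Oc3cc(OC)c(CC=C(C)C)c(OCOC)c3C(=O)C2(O)C=O)ccc1OCOC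
F15 | step 8 | (2R,3R)-3-hydroxy-7-methoxy-5-(methoxymethoxy)-2-[3-methoxy-4-(methoxymethoxy)phenyl]-6-(3-methylbut-2-en-1-yl)chroman-4-one | COc1cc([C@H]2Oc3cc(OC)c(CC=C(C)C)c(OCOC)c3C(=O)[C@@H]2O)ccc1OCOC
F16 | step 2 | 3,5-dimethoxyphenol | COc1cc(O)cc(OC)c1
F17 | step 2 | (3,5-dimethoxyphenoxy)triisopropylsilane | COc1cc(O[Si](C(C)C)(C(C)C)C(C)C)cc(OC)c1
F18 | step 2 | [2,6-dimethoxy-4-(triisopropylsilyloxy)phenyl]lithium | COc1cc(O[Si](C(C)C)(C(C)C)C(C)C)cc(OC)c1[Li]
F19 | step 2 | [3,5-dimethoxy-4-(3-methylbut-2-en-1-yl)phenoxy]triisopropylsilane | COc1cc(O[Si](C(C)C)(C(C)C)C(C)C)cc(OC)c1CC=C(C)C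
A1 | alternative 1 | 3,5-dimethoxy-4-(3-methylbut-2-en-1-yl)-2-(trimethylsilyl)phenyl trifluoromethanesulfonate | COc1cc(OS(=O)(=O)C(F)(F)F)c([Si](C)(C)C)c(OC)c1CC=C(C)C
A2 | alternative 1 | (4R,5S)-5-[3-methoxy-4-(methoxymethoxy)phenyl]-2,2-dimethyl-1,3-dioxolane-4-carboxylic acid | OC(=O)[C@@H]1OC(C)(C)O[C@H]1c1ccc(OCOC)c(OC)c1
A3 | alternative 1 | [2-hydroxy-4,6-dimethoxy-5-(3-methylbut-2-en-1-yl)phenyl]{(4R,5S)-5-[3-methoxy-4-(methoxymethoxy)phenyl]-2,2-dimethyl-1,3-dioxolan-4-yl}methanone | COc1cc(O)c(C(=O)[C@@H]2OC(C)(C)O[C@H]2c3ccc(OCOC)c(OC)c3)c(OC)c1CC=C(C)C
A4 | alternative 2 | (2R,3R)-6-(2-diazoacetyl)-3-(methoxymethoxy)-2-[3-methoxy-4-(methoxymethoxy)phenyl]-2,3-dihydro-4H-pyran-4-one | COc1cc([C@H]2OC(C(=O)C=[N+]=[N-])=CC(=O)[C@@H]2OCOC)ccc1OCOC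
A5 | alternative 2 | 1-methoxy-5-methylhex-4-en-1-yne | COC#CCC=C(C)C
A6 | alternative 2 | (2R,3R)-5-hydroxy-7-methoxy-3-(methoxymethoxy)-2-[3-methoxy-4-(methoxymethoxy)phenyl]-6-(3-methylbut-2-en-1-yl)chroman-4-one | COc1cc([C@H]2Oc3cc(OC)c(CC=C(C)C)c(O)c3C(=O)[C@@H]2OCOC)ccc1OCOC
A7 | alternative 3 | tert-butyl[(1-{2,4-dimethoxy-6-[((1S)-1-[3-methoxy-4-(methoxymethoxy)phenyl]prop-2-en-1-yl)oxy]-3-(3-methylbut-2-en-1-yl)phenyl}ethenyl)oxy]dimethylsilane (same spatial arrangement as C2 of the target) | COc1cc([C@H](C=C)Oc2cc(OC)c(CC=C(C)C)c(OC)c2C(=C)O[Si](C)(C)C(C)(C)C)ccc1OCOC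
A8 | alternative 3 | tert-butyl({(2S)-5,7-dimethoxy-2-[3-methoxy-4-(methoxymethoxy)phenyl]-6-(3-methylbut-2-en-1-yl)-2H-chromen-4-yl}oxy)dimethylsilane (same spatial arrangement as C2 of the target) | COc1cc([C@H]2Oc3cc(OC)c(CC=C(C)C)c(OC)c3C(O[Si](C)(C)C(C)(C)C)=C2)ccc1OCOC
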